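**Retrosynthetic overview**

1. Caraganin C ⇐ 4‑(arylethynyl)chroman bis‑silyl ether, by trans semi‑reduction of the alkyne and desilylation; the 4‑hydroxystyryl group is carried one oxidation level higher, as an alkyne, until the last step.
2. That chroman ⇐ one catalytic asymmetric operation on two halves: an o‑hydroxybenzyl propargylic alcohol (ring A, C4, alkyne) and an (E)‑1,3‑diarylpropene (C2, C3, the other two aryl groups). C3–C4 forms first, then the pyran ring closes at O1–C2; all three stereocentres are set here.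
3. Enabling feature: O1 sits on C8a, ortho to C4a, and C4 is benzylic to ring A with the 7‑OMe para to C4a, so O1–C8a–C4a–C4 is a latent o‑quinone methide. C2 carries the 2,4‑dimethoxyphenyl ring, whose ortho and para OMe groups stabilise positive charge at C2, so the C2=C3 alkene is nucleophilic at C3 and the C2 cation is captured by O1.
4. Fragments: 2‑hydroxy‑4‑methoxybenzaldehyde + aryl acetylide (Corey–Fuchs from a 4‑silyloxybenzaldehyde); 2,4‑dimethoxybenzaldehyde + a phenethyl Grignard reagent, then dehydration.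
5. Ring order: the three benzene rings are bought; the pyran ring is the only ring made (key step).

Key step: step 6

Assumption: the (R)‑series catalyst is written for step 6; which catalyst antipode delivers the (2R,3R,4S) product is fixed in a first run, and the mirror‑image catalyst is used if required.

**Route**

Step 1
Reactants: 1 4‑[(tert‑butyldimethylsilyl)oxy]benzaldehyde
Product: 2 tert‑butyl[4‑(2,2‑dibromoethenyl)phenoxy]dimethylsilane
Conditions: CBr4, PPh3, Zn dust, CH2Cl2, rt; then 1, 0 °C → rt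
Reagents that add atoms: carbon tetrabromide, BrC(Br)(Br)Br
Why: Corey–Fuchs (Ramirez) dibromo‑olefination, a Wittig‑type reaction of Ph3P=CBr2 with a non‑enolisable aryl aldehyde; the aryl silyl ether is inert and no stereocentre is formed.

Step 2
Reactants: 2 tert‑butyl[4‑(2,2‑dibromoethenyl)phenoxy]dimethylsilane; 3 2‑hydroxy‑4‑methoxybenzaldehyde
Product: 6 2‑(3‑{4‑[(tert‑butyldimethylsilyl)oxy]phenyl}‑1‑hydroxyprop‑2‑yn‑1‑yl)‑5‑methoxyphenol (racemic), via lithium acetylide 4 (not isolated), via lithium phenolate 5 (not isolated)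
Conditions: 2 (1.3 equiv), n‑BuLi (2.6 equiv), THF, −78 → 0 °C; separately 3, LiHMDS (1.0 equiv), THF, −78 °C; combine, −78 → 0 °C; aq. NH4Cl; chromatography on Et3N‑deactivated silica
Reagents that add atoms: none
Why: Second stage of the Corey–Fuchs sequence (Br/Li exchange, Fritsch–Buttenberg–Wiechell rearrangement, deprotonation) should give acetylide 4, which adds 1,2 to the formyl group of the pre‑formed phenolate 5; the carbinol centre is racemic on purpose because step 6 erases it.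

Step 3
Reactants: 7 4‑(2‑bromoethyl)phenol
Product: 8 [4‑(2‑bromoethyl)phenoxy](tert‑butyl)dimethylsilane
Conditions: TBSCl, imidazole, CH2Cl2, 0 °C → rt
Reagents that add atoms: tert‑butyldimethylsilyl chloride, CC(C)(C)[Si](C)(C)Cl
Why: Standard imidazole‑promoted O‑silylation of a phenol; the primary bromide should be untouched at this temperature.

Step 4
Reactants: 8 [4‑(2‑bromoethyl)phenoxy](tert‑butyl)dimethylsilane; 9 2,4‑dimethoxybenzaldehyde
Product: 11 3‑{4‑[(tert‑butyldimethylsilyl)oxy]phenyl}‑1‑(2,4‑dimethoxyphenyl)propan‑1‑ol (racemic), via Grignard reagent 10 (not isolated)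
Conditions: Mg, cat. I2, THF, 40 °C; then 9, 0 °C; aq. NH4Cl
Reagents that add atoms: none
Why: Grignard formation and 1,2‑addition to an aryl aldehyde; the carbinol centre is racemic and is removed in step 5.

Step 5
Reactants: 11 3‑{4‑[(tert‑butyldimethylsilyl)oxy]phenyl}‑1‑(2,4‑dimethoxyphenyl)propan‑1‑ol
Product: 12 tert‑butyl{4‑[(2E)‑3‑(2,4‑dimethoxyphenyl)prop‑2‑en‑1‑yl]phenoxy}dimethylsilane
Conditions: p‑TsOH·H2O (2 mol %), 4 Å MS, toluene, 50 °C
Reagents that add atoms: none
Why: Acid‑catalysed E1 dehydration through the 2,4‑dimethoxybenzylic cation should give the conjugated alkene under thermodynamic control (E); only one set of β‑hydrogens is available, so a single regioisomer is expected, and the aryl silyl ether tolerates catalytic acid in toluene.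

Step 6
Reactants: 6 2‑(3‑{4‑[(tert‑butyldimethylsilyl)oxy]phenyl}‑1‑hydroxyprop‑2‑yn‑1‑yl)‑5‑methoxyphenol; 12 tert‑butyl{4‑[(2E)‑3‑(2,4‑dimethoxyphenyl)prop‑2‑en‑1‑yl]phenoxy}dimethylsilane (1.5 equiv)
Product: 15 (2R,3R,4S)‑3‑{4‑[(tert‑butyldimethylsilyl)oxy]benzyl}‑4‑({4‑[(tert‑butyldimethylsilyl)oxy]phenyl}ethynyl)‑2‑(2,4‑dimethoxyphenyl)‑7‑methoxychromane, via alkynyl o‑quinone methide 13 (not isolated), via open benzylic cation 14 (not isolated)
Conditions: (R)‑3,3′‑bis(2,4,6‑triisopropylphenyl)‑H8‑BINOL N‑triflylphosphoramide (5 mol %), 5 Å MS, toluene, −20 → 0 °C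
Reagents that add atoms: none
Why: The chiral N‑triflylphosphoramide should ionise 6 with loss of water to the (E)‑alkynyl o‑quinone methide 13 and hold it as a hydrogen‑bonded contact ion pair; C3 of 12 (the alkene carbon remote from the 2,4‑dimethoxyphenyl ring) adds to C4, and the resulting 2,4‑dimethoxybenzylic cation 14 is captured by the phenolic O1 to forge the O1–C2 bond, a highly asynchronous, effectively stepwise oxa‑[4+2]. The closest known reaction type is the chiral Brønsted acid‑catalysed enantioselective [4+2] cycloaddition of o‑quinone methides, generated in situ from o‑hydroxybenzyl alcohols, with styrenes. The pyran ring is closed by 6‑exo‑trig attack of O1 on the cationic C2 (the C2=aryl oxocarbenium π‑bond is exocyclic), within an overall [4+2] topology. C4 is set by the catalyst pocket, which shields one face of 13 (absolute control); C3 follows from the endo approach of the (E)‑alkene with its aryl group over the (E)‑quinone methide (3,4‑trans); C2 follows from suprafacial collapse across the (E)‑alkene through a chair‑like closure with the aryl group equatorial (2,3‑trans), which is also the thermodynamic outcome because the O1–C2 bond can re‑ionise. The step needs C3 rather than C2 of 12 as the nucleophile and attack at C4 rather than at the distal alkyne carbon: the first is secured by the ortho/para methoxy groups that localise positive charge at C2, the second by the unhindered secondary C4 and by the fact that only the C4 adduct can close a six‑membered ring. Carrying the styryl group as an alkyne removes the oxa‑6π closure to a flav‑3‑ene and the second allylic terminus that a styryl quinone methide would offer.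

Step 7
Reactants: 15 (2R,3R,4S)‑3‑{4‑[(tert‑butyldimethylsilyl)oxy]benzyl}‑4‑({4‑[(tert‑butyldimethylsilyl)oxy]phenyl}ethynyl)‑2‑(2,4‑dimethoxyphenyl)‑7‑methoxychromane
Product: 18 caraganin C, via α‑silyl (Z)‑vinylsilane 16 (not isolated), via β‑silyl (Z)‑vinylsilane 17 (not isolated)
Conditions: [Cp*Ru(MeCN)3]PF6 (5 mol %), (EtO)3SiH (1.5 equiv), CH2Cl2, 0 °C → rt; evaporate; TBAF·3H2O (5 equiv), CuI (20 mol %), THF, 0 °C → rt, under Ar; aq. NH4Cl
Reagents that add atoms: none
Why: Ru‑catalysed trans‑hydrosilylation of the internal alkyne followed by copper‑assisted fluoride protodesilylation with retention (the alkyne‑to‑(E)‑alkene reduction sequence) should convert both silyl regioisomers 16 and 17 into the same (E)‑alkene, while the same fluoride cleaves both aryl silyl ethers; C2, C3 and C4 are not touched, since no metal hydride chain‑walk and no acid is involved.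

**Compound list**

1 | 4‑[(tert‑butyldimethylsilyl)oxy]benzaldehyde | O=Cc1ccc(O[Si](C)(C)C(C)(C)C)cc1 | starting material
2 | tert‑butyl[4‑(2,2‑dibromoethenyl)phenoxy]dimethylsilane | BrC(Br)=Cc1ccc(O[Si](C)(C)C(C)(C)C)cc1 | intermediate
3 | 2‑hydroxy‑4‑methoxybenzaldehyde | COc1ccc(C=O)c(O)c1 | starting material
4 | lithium {4‑[(tert‑butyldimethylsilyl)oxy]phenyl}acetylide | [Li]C#Cc1ccc(O[Si](C)(C)C(C)(C)C)cc1 | intermediate
5 | lithium 2‑formyl‑5‑methoxyphenolate | [Li+].[O-]c1cc(OC)ccc1C=O | intermediate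
6 | 2‑(3‑{4‑[(tert‑butyldimethylsilyl)oxy]phenyl}‑1‑hydroxyprop‑2‑yn‑1‑yl)‑5‑methoxyphenol (racemic) | COc1ccc(C(O)C#Cc2ccc(O[Si](C)(C)C(C)(C)C)cc2)c(O)c1 | intermediate
7 | 4‑(2‑bromoethyl)phenol | Oc1ccc(CCBr)cc1 | starting material
8 | [4‑(2‑bromoethyl)phenoxy](tert‑butyl)dimethylsilane | BrCCc1ccc(O[Si](C)(C)C(C)(C)C)cc1 | intermediate
9 | 2,4‑dimethoxybenzaldehyde | COc1ccc(C=O)c(OC)c1 | starting material
10 | (2‑{4‑[(tert‑butyldimethylsilyl)oxy]phenyl}ethyl)magnesium bromide | Br[Mg]CCc1ccc(O[Si](C)(C)C(C)(C)C)cc1 | intermediate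
11 | 3‑{4‑[(tert‑butyldimethylsilyl)oxy]phenyl}‑1‑(2,4‑dimethoxyphenyl)propan‑1‑ol (racemic) | COc1ccc(C(O)CCc2ccc(O[Si](C)(C)C(C)(C)C)cc2)c(OC)c1 | intermediate
12 | tert‑butyl{4‑[(2E)‑3‑(2,4‑dimethoxyphenyl)prop‑2‑en‑1‑yl]phenoxy}dimethylsilane | COc1ccc(/C=C/Cc2ccc(O[Si](C)(C)C(C)(C)C)cc2)c(OC)c1 | intermediate
13 | (6E)‑6‑(3‑{4‑[(tert‑butyldimethylsilyl)oxy]phenyl}prop‑2‑yn‑1‑ylidene)‑3‑methoxycyclohexa‑2,4‑dien‑1‑one | O=C1C=C(OC)C=C/C1=C\C#Cc1ccc(O[Si](C)(C)C(C)(C)C)cc1 | intermediate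
14 | 2‑{4‑[(tert‑butyldimethylsilyl)oxy]benzyl}‑5‑{4‑[(tert‑butyldimethylsilyl)oxy]phenyl}‑1‑(2,4‑dimethoxyphenyl)‑3‑(2‑hydroxy‑4‑methoxyphenyl)pent‑4‑yn‑1‑ylium, chain C2/C3 configured as C3/C4 of 15, paired with the catalyst anion | COc1ccc([C@H](C#Cc2ccc(O[Si](C)(C)C(C)(C)C)cc2)[C@@H](Cc2ccc(O[Si](C)(C)C(C)(C)C)cc2)[CH+]c2ccc(OC)cc2OC)c(O)c1 | intermediate
15 | (2R,3R,4S)‑3‑{4‑[(tert‑butyldimethylsilyl)oxy]benzyl}‑4‑({4‑[(tert‑butyldimethylsilyl)oxy]phenyl}ethynyl)‑2‑(2,4‑dimethoxyphenyl)‑7‑methoxychromane (same spatial arrangement as the target; the C4 descriptor differs only through CIP priorities) | COc1ccc2c(c1)O[C@@H](c1ccc(OC)cc1OC)[C@H](Cc1ccc(O[Si](C)(C)C(C)(C)C)cc1)[C@H]2C#Cc1ccc(O[Si](C)(C)C(C)(C)C)cc1 | intermediate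
16 | (2R,3R,4R)‑3‑{4‑[(tert‑butyldimethylsilyl)oxy]benzyl}‑4‑[(Z)‑2‑{4‑[(tert‑butyldimethylsilyl)oxy]phenyl}‑1‑(triethoxysilyl)ethenyl]‑2‑(2,4‑dimethoxyphenyl)‑7‑methoxychromane (silicon on the alkene carbon attached to C4) | COc1ccc2c(c1)O[C@@H](c1ccc(OC)cc1OC)[C@H](Cc1ccc(O[Si](C)(C)C(C)(C)C)cc1)[C@H]2/C(=C/c1ccc(O[Si](C)(C)C(C)(C)C)cc1)[Si](OCC)(OCC)OCC | intermediate
17 | (2R,3R,4S)‑3‑{4‑[(tert‑butyldimethylsilyl)oxy]benzyl}‑4‑[(Z)‑2‑{4‑[(tert‑butyldimethylsilyl)oxy]phenyl}‑2‑(triethoxysilyl)ethenyl]‑2‑(2,4‑dimethoxyphenyl)‑7‑methoxychromane (silicon on the alkene carbon bearing the aryl ring) | COc1ccc2c(c1)O[C@@H](c1ccc(OC)cc1OC)[C@H](Cc1ccc(O[Si](C)(C)C(C)(C)C)cc1)[C@H]2/C=C(/c1ccc(O[Si](C)(C)C(C)(C)C)cc1)[Si](OCC)(OCC)OCC | intermediate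
18 | caraganin C, 4‑{[(2R,3R,4R)‑2‑(2,4‑dimethoxyphenyl)‑4‑[(E)‑2‑(4‑hydroxyphenyl)ethenyl]‑7‑methoxy‑3,4‑dihydro‑2H‑chromen‑3‑yl]methyl}phenol | COc1ccc2c(c1)O[C@@H](c1ccc(OC)cc1OC)[C@H](Cc1ccc(O)cc1)[C@H]2/C=C/c1ccc(O)cc1 | target

**Summary**

Total step count: 7. Longest linear sequence: 5 steps (steps 3, 4, 5, 6, 7).

**Steps most likely to fail**

Step 6. The catalyst may discriminate the two faces of the bound quinone methide poorly, because the alkene carries no hydrogen‑bond donor to anchor it, and acid‑triggered oligomerisation of the electron‑rich alkene may compete. Fallback: setting out from 6 and 12, the cycloaddition is run with an achiral acid (diphenyl phosphate, 10 mol %, toluene, 0 °C). This should give the all‑trans chroman as the racemate, that is 15 together with the (2S,3S,4R)‑enantiomer of 15 F1. Preparative SFC on a chiral stationary phase then separates the two, and the route is rejoined at 15.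

Step 7. The cationic Cp*Ru catalyst may be sequestered by the electron‑rich arenes as η6‑arene complexes, stalling the hydrosilylation, and alkene geometry may be lost during fluoride protodesilylation of the aryl‑substituted vinylsilane. Fallback: setting out from 15, Lindlar semi‑hydrogenation (Pd/CaCO3/Pb, quinoline, H2, EtOAc) should give the (Z)‑alkene bis‑silyl ether F2. Iodine‑catalysed Z→E isomerisation (I2, 5 mol %, CH2Cl2, visible light) should then give the (E)‑alkene bis‑silyl ether F3, and TBAF (THF, 0 °C) should cleave both silyl ethers to return to the route at 18.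

Step 5. The product styrene may dimerise or oligomerise cationically under the acid that forms it, and the dehydration may not be fully E‑selective. Fallback: setting out from 8, displacement of bromide with 1‑phenyl‑1H‑tetrazole‑5‑thiol (Et3N, THF, 50 °C) should give the tetrazolyl sulfide F4. Oxidation (m‑CPBA, NaHCO3, CH2Cl2) should give the tetrazolyl sulfone F5, and Julia–Kocienski olefination with 9 (KHMDS, DME, −60 °C → rt) should give the (E)‑alkene directly, rejoining the route at 12.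

**Further compounds**

F1 | step 6 | (2S,3S,4R)‑enantiomer of 15 | COc1ccc2c(c1)O[C@H](c1ccc(OC)cc1OC)[C@@H](Cc1ccc(O[Si](C)(C)C(C)(C)C)cc1)[C@@H]2C#Cc1ccc(O[Si](C)(C)C(C)(C)C)cc1
F2 | step 7 | (2R,3R,4R)‑3‑{4‑[(tert‑butyldimethylsilyl)oxy]benzyl}‑4‑[(Z)‑2‑{4‑[(tert‑butyldimethylsilyl)oxy]phenyl}ethenyl]‑2‑(2,4‑dimethoxyphenyl)‑7‑methoxychromane | COc1ccc2c(c1)O[C@@H](c1ccc(OC)cc1OC)[C@H](Cc1ccc(O[Si](C)(C)C(C)(C)C)cc1)[C@H]2/C=C\c1ccc(O[Si](C)(C)C(C)(C)C)cc1
F3 | step 7 | (2R,3R,4R)‑3‑{4‑[(tert‑butyldimethylsilyl)oxy]benzyl}‑4‑[(E)‑2‑{4‑[(tert‑butyldimethylsilyl)oxy]phenyl}ethenyl]‑2‑(2,4‑dimethoxyphenyl)‑7‑methoxychromane | COc1ccc2c(c1)O[C@@H](c1ccc(OC)cc1OC)[C@H](Cc1ccc(O[Si](C)(C)C(C)(C)C)cc1)[C@H]2/C=C/c1ccc(O[Si](C)(C)C(C)(C)C)cc1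
F4 | step 5 | 5‑[(2‑{4‑[(tert‑butyldimethylsilyl)oxy]phenyl}ethyl)sulfanyl]‑1‑phenyl‑1H‑tetrazole | CC(C)(C)[Si](C)(C)Oc1ccc(CCSc2nnnn2-c2ccccc2)cc1
F5 | step 5 | 5‑[(2‑{4‑[(tert‑butyldimethylsilyl)oxy]phenyl}ethyl)sulfonyl]‑1‑phenyl‑1H‑tetrazole | CC(C)(C)[Si](C)(C)Oc1ccc(CCS(=O)(=O)c2nnnn2-c2ccccc2)cc1
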